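**Plan**
- Ring atoms carry shikimate numbers (C1 ester-bearing, C2 vinylic CH, C3–C5 oxygenated, C6 CH2). Retrosynthesis cuts the acyl C–O bonds at O-5 and O-3, then the ring bond C2–C3, then C1=C2 (C2 from formaldehyde), then C6–C1.
- Enabling feature: C4/C5 are a trans (threo) diol flanked by C3 and C6, so C3–C4–C5–C6 is the four-carbon chain of D-threitol (reduced D-tartrate). The bond C2–C3 of the cyclohexene joins a vinylic carbon to an allylic carbinol carbon, the mark of an alkenylchromium addition to an aldehyde.
- Forward: the chain is extended at C6 by phosphonoacetate alkylation, methylenated and brominated to the (E)-β-bromoacrylate, and the C3 aldehyde is unveiled. The only ring, the cyclohexene, then closes at C2–C3; O-3 is acylated, the acetonide removed and O-5 acylated.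
- Stereochemistry: C4 and C5 come from the chiral-pool diol; C3 is set in the ring closure by attack anti to the C4–O bond. The bromide geometry comes from anti elimination and the side-chain alkenes from the purchased (E)-acid.

Key step: step 8

Assumption: the closure in step 8 is taken to follow the Felkin–Anh sense and give the 3R (3,4-cis) carbinol 12 as the main epimer; the starting diol 1 is bought as the commercial D-tartrate-derived acetonide.

**Step 1**
Reactants: 1 (−)-2,3-O-isopropylidene-D-threitol
Product: 2 [(4R,5R)-5-({[tert-butyl(dimethyl)silyl]oxy}methyl)-2,2-dimethyl-1,3-dioxolan-4-yl]methanol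
Conditions: NaH (1.0 equiv), THF, 0 °C to rt; then TBSCl (1.0 equiv)
Reagents that add atoms: tert-butyldimethylsilyl chloride, CC(C)(C)[Si](C)(C)Cl
Why: O-silylation of the sparingly soluble monosodium alkoxide of a C2-symmetric diol should stop at the mono-ether, and either hydroxyl gives the same product.

**Step 2**
Reactants: 2 mono-TBS ether
Product: 3 [(4R,5R)-5-({[tert-butyl(dimethyl)silyl]oxy}methyl)-2,2-dimethyl-1,3-dioxolan-4-yl]methyl trifluoromethanesulfonate
Conditions: Tf2O, pyridine, CH2Cl2, −20 °C; short silica plug, used at once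
Reagents that add atoms: trifluoromethanesulfonic anhydride, O=S(=O)(OS(=O)(=O)C(F)(F)F)C(F)(F)F
Why: Sulfonylation of the primary alcohol should give the triflate, the leaving group needed because this β-oxygenated, β-branched primary carbon is a slow SN2 centre.

**Step 3**
Reactants: 3 triflate; 4 trimethyl phosphonoacetate
Product: 5 methyl 3-[(4R,5R)-5-({[tert-butyl(dimethyl)silyl]oxy}methyl)-2,2-dimethyl-1,3-dioxolan-4-yl]-2-(dimethoxyphosphoryl)propanoate (both C2 epimers)
Conditions: 4 (2.5 equiv), NaH (2.4 equiv), THF–DMF, 0 °C; then 3, 0 °C to rt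
Reagents that add atoms: none
Why: SN2 C-alkylation of the stabilised phosphonoacetate carbanion by a primary triflate should form the C6–C1 bond; excess nucleophile suppresses dialkylation, and the new α-centre is erased in step 4.

**Step 4**
Reactants: 5 alkylated phosphonoacetate
Product: 6 methyl 2-{[(4R,5R)-5-({[tert-butyl(dimethyl)silyl]oxy}methyl)-2,2-dimethyl-1,3-dioxolan-4-yl]methyl}prop-2-enoate
Conditions: 37% aq. HCHO, K2CO3, THF, rt to 40 °C
Reagents that add atoms: formaldehyde, C=O
Why: Horner–Wadsworth–Emmons methylenation of an α-alkyl phosphonoacetate with aqueous formaldehyde under carbonate conditions should deliver the 2-substituted acrylate and so install C2, leaving silyl ether and ketal untouched.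

**Step 5**
Reactants: 6 2-substituted acrylate
Product: 8 methyl (E)-3-bromo-2-{[(4R,5R)-5-({[tert-butyl(dimethyl)silyl]oxy}methyl)-2,2-dimethyl-1,3-dioxolan-4-yl]methyl}prop-2-enoate, via vicinal dibromide 7 (not isolated)
Conditions: Br2 (1.05 equiv), CH2Cl2, 0 °C, dark; then DBU (1.1 equiv), 0 °C to rt
Reagents that add atoms: bromine, BrBr
Why: Bromine addition followed by E2 dehydrobromination, as in the bromination–dehydrobromination of methacrylates, should remove the more acidic CHBr hydrogen anti to the tertiary bromide from the rotamer that keeps the remaining bromine away from the ester, placing Br cis to the C6 methylene (E).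

**Step 6**
Reactants: 8 (E)-bromoacrylate silyl ether
Product: 9 methyl (E)-3-bromo-2-{[(4R,5R)-5-(hydroxymethyl)-2,2-dimethyl-1,3-dioxolan-4-yl]methyl}prop-2-enoate
Conditions: HF·pyridine, pyridine, THF, 0 °C to rt
Reagents that add atoms: none
Why: Fluoride-driven desilylation under pyridine-buffered, non-basic conditions should free the primary alcohol without opening the ketal or adding to the β-bromoacrylate.

**Step 7**
Reactants: 9 primary alcohol
Product: 10 methyl (E)-3-bromo-2-{[(4R,5S)-5-formyl-2,2-dimethyl-1,3-dioxolan-4-yl]methyl}prop-2-enoate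
Conditions: Dess–Martin periodinane, CH2Cl2, 0 °C to rt; used crude
Reagents that add atoms: none
Why: Dess–Martin oxidation is non-basic, so the α-alkoxy aldehyde should form without epimerisation at C4, the trans-dioxolane being the more stable arrangement in any case.

**Step 8**
Reactants: 10 bromoacrylate aldehyde
Product: 12 methyl 4,5-O-isopropylideneshikimate, via alkenylchromium dichloride 11 (not isolated)
Conditions: CrCl2 (5 equiv), NiCl2 (2 mol %), degassed DMF, 0.005 M, rt
Reagents that add atoms: none
Why: CrCl2 reduces NiCl2 to zerovalent nickel, which inserts into the activated C2–Br bond with retention of the (E) geometry; transmetallation to trivalent chromium gives alkenylchromium 11, an oxophilic and weakly basic nucleophile that adds to the C3 aldehyde and leaves ester and ketal alone. The closest known reaction type is the intramolecular Nozaki–Hiyama–Kishi coupling of alkenyl halides, β-haloacrylates included, with aldehydes. The cyclohexene closes in the 6-exo-trig mode, which is possible only because bromine is cis to the C6 methylene and is helped by the trans-dioxolane holding the two arms gauche. The new C3 stereocentre is controlled by C4: in the half-chair trans-fused to the dioxolane the C4–O bond is equatorial, so C2 must attack anti to it (Felkin–Anh arrangement) with the carbonyl oxygen gauche to C5, which should give the 3,4-cis carbinol (3R). The step needs facial selectivity at the aldehyde and cyclisation in preference to oligomerisation; the first rests on the C4 oxygen and the ring fusion, the second on high dilution.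

**Step 9**
Reactants: 12 methyl 4,5-O-isopropylideneshikimate; 13 (E)-3-methylpent-2-enoic acid
Product: 14 methyl 4,5-O-isopropylidene-3-O-[(E)-3-methylpent-2-enoyl]shikimate
Conditions: 13 (1.5 equiv), DCC, DMAP (cat.), CH2Cl2, 0 °C to rt
Reagents that add atoms: none
Why: Steglich esterification acylates the only free hydroxyl without breaking the C3–O bond, so the C3 configuration is retained, and the mild conditions should preserve the (E) geometry of the acyl group.

**Step 10**
Reactants: 14 C3 ester acetonide
Product: 15 methyl 3-O-[(E)-3-methylpent-2-enoyl]shikimate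
Conditions: AcOH–H2O (4:1), 40 °C
Reagents that add atoms: none
Why: Acid-catalysed ketal hydrolysis should cleave the strained trans-fused dioxolane under conditions too mild to hydrolyse the esters or to promote acyl migration.

**Step 11**
Reactants: 15 4,5-diol; 13 (E)-3-methylpent-2-enoic acid
Product: 16 methyl 3,5-bis-O-[(E)-3-methylpent-2-enoyl]shikimate (target)
Conditions: 13 (1.05 equiv), DCC, DMAP (cat.), CH2Cl2, −20 to 0 °C
Reagents that add atoms: none
Why: Regioselective Steglich acylation should favour O-5, whose neighbour is the C6 methylene, over O-4, which is flanked by two oxygenated carbons, in line with the known preference of methyl shikimate for 3,5-bis-functionalisation.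

**Compound list**
1 | (−)-2,3-O-isopropylidene-D-threitol, [(4R,5R)-2,2-dimethyl-1,3-dioxolane-4,5-diyl]dimethanol | OC[C@H]1OC(C)(C)O[C@@H]1CO | starting material
2 | [(4R,5R)-5-({[tert-butyl(dimethyl)silyl]oxy}methyl)-2,2-dimethyl-1,3-dioxolan-4-yl]methanol | OC[C@H]1OC(C)(C)O[C@@H]1CO[Si](C)(C)C(C)(C)C | intermediate
3 | [(4R,5R)-5-({[tert-butyl(dimethyl)silyl]oxy}methyl)-2,2-dimethyl-1,3-dioxolan-4-yl]methyl trifluoromethanesulfonate | FC(F)(F)S(=O)(=O)OC[C@H]1OC(C)(C)O[C@@H]1CO[Si](C)(C)C(C)(C)C | intermediate
4 | trimethyl phosphonoacetate | COC(=O)CP(=O)(OC)OC | starting material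
5 | methyl 3-[(4R,5R)-5-({[tert-butyl(dimethyl)silyl]oxy}methyl)-2,2-dimethyl-1,3-dioxolan-4-yl]-2-(dimethoxyphosphoryl)propanoate, both C2 epimers | COC(=O)C(C[C@H]1OC(C)(C)O[C@@H]1CO[Si](C)(C)C(C)(C)C)P(=O)(OC)OC | intermediate
6 | methyl 2-{[(4R,5R)-5-({[tert-butyl(dimethyl)silyl]oxy}methyl)-2,2-dimethyl-1,3-dioxolan-4-yl]methyl}prop-2-enoate | C=C(C[C@H]1OC(C)(C)O[C@@H]1CO[Si](C)(C)C(C)(C)C)C(=O)OC | intermediate
7 | methyl 2,3-dibromo-2-{[(4R,5R)-5-({[tert-butyl(dimethyl)silyl]oxy}methyl)-2,2-dimethyl-1,3-dioxolan-4-yl]methyl}propanoate, both C2 epimers | BrCC(Br)(C[C@H]1OC(C)(C)O[C@@H]1CO[Si](C)(C)C(C)(C)C)C(=O)OC | intermediate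
8 | methyl (E)-3-bromo-2-{[(4R,5R)-5-({[tert-butyl(dimethyl)silyl]oxy}methyl)-2,2-dimethyl-1,3-dioxolan-4-yl]methyl}prop-2-enoate | COC(=O)/C(=C/Br)C[C@H]1OC(C)(C)O[C@@H]1CO[Si](C)(C)C(C)(C)C | intermediate
9 | methyl (E)-3-bromo-2-{[(4R,5R)-5-(hydroxymethyl)-2,2-dimethyl-1,3-dioxolan-4-yl]methyl}prop-2-enoate | COC(=O)/C(=C/Br)C[C@H]1OC(C)(C)O[C@@H]1CO | intermediate
10 | methyl (E)-3-bromo-2-{[(4R,5S)-5-formyl-2,2-dimethyl-1,3-dioxolan-4-yl]methyl}prop-2-enoate | COC(=O)/C(=C/Br)C[C@H]1OC(C)(C)O[C@@H]1C=O | intermediate
11 | alkenylchromium dichloride derived from 10 (CrCl2 unit on C2 in place of Br, geometry retained, trivalent chromium) | COC(=O)/C(=C/[Cr](Cl)Cl)C[C@H]1OC(C)(C)O[C@@H]1C=O | intermediate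
12 | methyl 4,5-O-isopropylideneshikimate (3-OH free and cis to O-4; O-4 and O-5 trans, bridged by CMe2) | O[C@@H]1C=C(C(=O)OC)C[C@H]2OC(C)(C)O[C@H]12 | intermediate
13 | (E)-3-methylpent-2-enoic acid | CC/C(C)=C/C(=O)O | starting material
14 | methyl 4,5-O-isopropylidene-3-O-[(E)-3-methylpent-2-enoyl]shikimate | CC/C(C)=C/C(=O)O[C@@H]1C=C(C(=O)OC)C[C@H]2OC(C)(C)O[C@H]12 | intermediate
15 | methyl 3-O-[(E)-3-methylpent-2-enoyl]shikimate | CC/C(C)=C/C(=O)O[C@@H]1C=C(C(=O)OC)C[C@@H](O)[C@@H]1O | intermediate
16 | methyl 3,5-bis-O-[(E)-3-methylpent-2-enoyl]shikimate, CNP0268575.1 | CC/C(C)=C/C(=O)O[C@@H]1C=C(C(=O)OC)C[C@@H](OC(=O)/C=C(\C)CC)[C@@H]1O | target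

**Step count and risks**
Total step count: 11. Longest linear sequence: 11 steps (1 to 16); 4 and 13 are purchased.

Steps most likely to fail:

1. Step 8 (ring closure). Facial selectivity at the C3 aldehyde may be poor if chelation of chromium between O-3 and O-4 competes with the Felkin–Anh arrangement, so that the 3,4-trans carbinol forms in quantity. The fallback sets out from 10 and comes back at 14. The same closure then supplies methyl 4,5-O-isopropylidene-3-epi-shikimate F4, which is esterified with 13 under Mitsunobu conditions (PPh3, DIAD, THF, 0 °C). SN2 inversion at the allylic C3 gives 14, so both epimers reach the same ester, one by retentive acylation and one by invertive esterification.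

2. Step 5 (bromination and dehydrobromination). Hydrogen bromide may be lost toward C6, giving a 2-(bromomethyl)alk-2-enoate, or the elimination may give the (Z)-bromide, whose bromine is trans to C6 and cannot close the ring. The fallback sets out from 6 and comes back at 8. Saponification (LiOH, THF–H2O) gives 2-{[(4R,5R)-5-({[tert-butyl(dimethyl)silyl]oxy}methyl)-2,2-dimethyl-1,3-dioxolan-4-yl]methyl}prop-2-enoic acid F1. Bromine addition gives the 2,3-dibromo acid F2, which is treated without isolation with KOH in ethanol. In the carboxylate the departing hydrogen and bromide are anti and the remaining bromine avoids the anionic carboxylate, the classical way to (E)-3-bromo-2-alkylacrylic acids, giving the (E)-3-bromo acid F3. Methylation (MeI, K2CO3, DMF) then returns 8.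

3. Step 11 (selective acylation of O-5). Discrimination between O-5 and O-4 may be insufficient, or DMAP may promote migration of the C3 acyl group to the cis O-4. The fallback sets out from 12 and comes back at 16.
   - Aqueous trifluoroacetic acid gives methyl shikimate F5.
   - TESCl (2.1 equiv) and imidazole at low temperature, by analogy with the established 3,5-bis-silylation of methyl shikimate with bulky silyl chlorides, give methyl 3,5-bis-O-(triethylsilyl)shikimate F6.
   - TBSOTf and 2,6-lutidine silylate the hindered O-4 to give methyl 4-O-(tert-butyldimethylsilyl)-3,5-bis-O-(triethylsilyl)shikimate F7.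
   - PPTS in methanol removes only the triethylsilyl groups, giving methyl 4-O-(tert-butyldimethylsilyl)shikimate F8.
   - Double Steglich esterification with excess 13 gives methyl 4-O-(tert-butyldimethylsilyl)-3,5-bis-O-[(E)-3-methylpent-2-enoyl]shikimate F9.
   - HF·pyridine then frees O-4 to give 16.

**Further compounds**
F1 | step 5 | 2-{[(4R,5R)-5-({[tert-butyl(dimethyl)silyl]oxy}methyl)-2,2-dimethyl-1,3-dioxolan-4-yl]methyl}prop-2-enoic acid | C=C(C[C@H]1OC(C)(C)O[C@@H]1CO[Si](C)(C)C(C)(C)C)C(=O)O
F2 | step 5 | 2,3-dibromo-2-{[(4R,5R)-5-({[tert-butyl(dimethyl)silyl]oxy}methyl)-2,2-dimethyl-1,3-dioxolan-4-yl]methyl}propanoic acid | BrCC(Br)(C[C@H]1OC(C)(C)O[C@@H]1CO[Si](C)(C)C(C)(C)C)C(=O)O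
F3 | step 5 | (E)-3-bromo-2-{[(4R,5R)-5-({[tert-butyl(dimethyl)silyl]oxy}methyl)-2,2-dimethyl-1,3-dioxolan-4-yl]methyl}prop-2-enoic acid | OC(=O)/C(=C/Br)C[C@H]1OC(C)(C)O[C@@H]1CO[Si](C)(C)C(C)(C)C
F4 | step 8 | methyl 4,5-O-isopropylidene-3-epi-shikimate | O[C@H]1C=C(C(=O)OC)C[C@H]2OC(C)(C)O[C@H]12
F5 | step 11 | methyl shikimate | O[C@@H]1C=C(C(=O)OC)C[C@@H](O)[C@@H]1O
F6 | step 11 | methyl 3,5-bis-O-(triethylsilyl)shikimate | CC[Si](CC)(CC)O[C@@H]1C=C(C(=O)OC)C[C@@H](O[Si](CC)(CC)CC)[C@@H]1O
F7 | step 11 | methyl 4-O-(tert-butyldimethylsilyl)-3,5-bis-O-(triethylsilyl)shikimate | CC[Si](CC)(CC)O[C@@H]1C=C(C(=O)OC)C[C@@H](O[Si](CC)(CC)CC)[C@@H]1O[Si](C)(C)C(C)(C)C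
F8 | step 11 | methyl 4-O-(tert-butyldimethylsilyl)shikimate | O[C@@H]1C=C(C(=O)OC)C[C@@H](O)[C@@H]1O[Si](C)(C)C(C)(C)C
F9 | step 11 | methyl 4-O-(tert-butyldimethylsilyl)-3,5-bis-O-[(E)-3-methylpent-2-enoyl]shikimate | CC/C(C)=C/C(=O)O[C@@H]1C=C(C(=O)OC)C[C@@H](OC(=O)/C=C(\C)CC)[C@@H]1O[Si](C)(C)C(C)(C)C
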